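**Retrosynthetic overview**
1. Target 15 ⇐ E-selective cross-metathesis of the 6-vinyl dihydropyranone 8 with the side-chain alkene 14 (C1'=C2' bond, last step).
2. 8 ⇐ ring-closing metathesis of the tiglate/acrylate diester 7 of C2-symmetric (3S,4S)-hexa-1,5-diene-3,4-diol 5. This is the only ring and it is closed late. Because 5 is C2-symmetric, monotigloylation can give only one monoester.
3. 5 ⇐ L-tartaric acid acetonide diacid 2 by a twofold light-driven, nickel-catalysed decarboxylative vinylation, which forms both C–C bonds next to the ring stereocentres.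
4. 14 ⇐ (2S,3Z)-pent-3-en-2-ol 11 by a hydroxy-directed singlet-oxygen ene reaction (C3'–O bond, threo), and 11 ⇐ (S)-but-3-yn-2-ol 9.

Assumption: the target is the (5S,6S,3'S,4'S) isomer read from the SMILES (the diacetate of phomopsolide B); 1, 9, vinyl bromide, tigloyl chloride and acryloyl chloride are bought.

**Step 1**
Reactants: 1 dimethyl (4R,5R)-2,2-dimethyl-1,3-dioxolane-4,5-dicarboxylate
Product: 2 (4R,5R)-2,2-dimethyl-1,3-dioxolane-4,5-dicarboxylic acid
Conditions: KOH (2.2 equiv), MeOH/H2O, 0 °C to rt; then 1 M HCl to pH 2 at 0 °C, EtOAc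
Reagents that add atoms: potassium hydroxide, [K+].[OH-]
Why: Ester saponification; the trans-acetonide is the stable isomer, so the two bought stereocentres are kept, and the ketal survives brief cold acidification.

**Step 2**
Reactants: 2 (4R,5R)-2,2-dimethyl-1,3-dioxolane-4,5-dicarboxylic acid
Product: 4 (4S,5S)-4,5-diethenyl-2,2-dimethyl-1,3-dioxolane, via monovinyl acid 3 (not isolated)
Conditions: vinyl bromide (1.0 M in THF, 6 equiv), [Ir{dF(CF3)ppy}2(dtbbpy)]PF6 (2 mol%), NiCl2(dme) (10 mol%), dtbbpy (12 mol%), Cs2CO3 (2.2 equiv), DMSO, 450 nm LEDs, 25 °C, sealed vessel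
Reagents that add atoms: vinyl bromide, C=CBr
Why: Proposed new method: a twofold nickel/photoredox decarboxylative vinylation of a vicinal α-oxy diacid, in which the excited trivalent iridium photocatalyst oxidises each cesium carboxylate in turn, loss of CO2 gives a 1,3-dioxolan-4-yl radical, zerovalent nickel inserts into vinyl bromide, the divalent vinylnickel bromide captures the radical on the face anti to the neighbouring ring substituent and trivalent nickel reductively eliminates, so the first vinyl group enters trans to the remaining carboxylate (3) and the second trans to the first, relaying the tartrate configuration into trans-(4S,5S)-4 without passing through the epimerisable tartraldehyde; the closest known reaction type is the nickel/photoredox decarboxylative coupling of single α-oxy acids with vinyl halides.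

**Step 3**
Reactants: 4 (4S,5S)-4,5-diethenyl-2,2-dimethyl-1,3-dioxolane
Product: 5 (3S,4S)-hexa-1,5-diene-3,4-diol
Conditions: AcOH/H2O (4:1), 50 °C
Reagents that add atoms: none
Why: Acid-catalysed acetal hydrolysis; the allylic C–O bonds are not ionised under these mild conditions, so both stereocentres are kept.

**Step 4**
Reactants: 5 (3S,4S)-hexa-1,5-diene-3,4-diol
Product: 6 (3S,4S)-4-hydroxyhexa-1,5-dien-3-yl (2E)-2-methylbut-2-enoate
Conditions: tigloyl chloride (0.95 equiv, slow addition), pyridine, CH2Cl2, −40 to 0 °C; recovered 5 recycled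
Reagents that add atoms: tigloyl chloride, C/C=C(\C)C(=O)Cl
Why: Monoacylation with an acid chloride; the two hydroxyl groups of C2-symmetric 5 are equivalent, so only one monoester can form, the first ester slows the second acylation, and acyl migration is degenerate.

**Step 5**
Reactants: 6 (3S,4S)-4-hydroxyhexa-1,5-dien-3-yl (2E)-2-methylbut-2-enoate
Product: 7 (3S,4S)-4-(prop-2-enoyloxy)hexa-1,5-dien-3-yl (2E)-2-methylbut-2-enoate
Conditions: acryloyl chloride (1.5 equiv), i-Pr2NEt, CH2Cl2, −20 to 0 °C
Reagents that add atoms: acryloyl chloride, C=CC(=O)Cl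
Why: Esterification of the remaining secondary alcohol with an acid chloride under amine base; no stereocentre is touched.

**Step 6**
Reactants: 7 (3S,4S)-4-(prop-2-enoyloxy)hexa-1,5-dien-3-yl (2E)-2-methylbut-2-enoate
Product: 8 (2S,3S)-2-ethenyl-6-oxo-3,6-dihydro-2H-pyran-3-yl (2E)-2-methylbut-2-enoate
Conditions: second-generation Grubbs catalyst RuCl2(=CHPh)(H2IMes)(PCy3) (5 mol%), CH2Cl2 (5 mM), 40 °C
Reagents that add atoms: none
Why: Ring-closing metathesis; the acrylate closes onto the vinyl group of the neighbouring tiglate-bearing carbon because the six-membered dihydropyranone forms faster than the butenolide, the trisubstituted tiglate is inert, and the cis C5–O/C6–vinyl relation follows directly from the threo diol.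

**Step 7**
Reactants: 9 (S)-but-3-yn-2-ol
Product: 10 (S)-pent-3-yn-2-ol
Conditions: n-BuLi (2.1 equiv), THF, −78 to 0 °C; MeI (1.0 equiv), −78 °C to rt; then H2O
Reagents that add atoms: iodomethane, CI
Why: Alkylation of the lithium acetylide of the alkoxide/acetylide dianion; the acetylide carbon is far more nucleophilic than the lithium alkoxide, and the carbinol stereocentre is not involved.

**Step 8**
Reactants: 10 (S)-pent-3-yn-2-ol
Product: 11 (2S,3Z)-pent-3-en-2-ol
Conditions: H2 (1 atm), Pd/CaCO3 poisoned with Pb(OAc)2, quinoline, pentane, 0 °C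
Reagents that add atoms: none
Why: Lindlar semihydrogenation; syn addition of H2 gives the Z-alkene that the next step needs for allylic-strain control.

**Step 9**
Reactants: 11 (2S,3Z)-pent-3-en-2-ol
Product: 14 (3S,4S)-pent-1-ene-3,4-diyl diacetate, via hydroperoxide 12 (not isolated), via diol 13 (not isolated)
Conditions: O2, 5,10,15,20-tetraphenylporphyrin (0.2 mol%), CH2Cl2, −20 °C, white LEDs; then PPh3 (1.05 equiv), 0 °C; then Ac2O, pyridine, DMAP (cat.), rt
Reagents that add atoms: dioxygen, O=O; acetic anhydride, CC(=O)OC(C)=O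
Why: Hydroxy-directed Schenck ene reaction of singlet oxygen, in which 1,3-allylic strain of the Z-alkene holds the carbinol H in the olefin plane and the OH hydrogen-bonds the incoming oxygen to its own face, so the new C3–O bond forms threo (2S,3S) to the bought stereocentre (about 93:7 expected from the parent racemic case, minor epimer removed after step 10) with hydrogen abstraction from the methyl group giving the terminal alkene; phosphine reduction and acetylation follow in the same flask.

**Step 10**
Reactants: 8 (2S,3S)-2-ethenyl-6-oxo-3,6-dihydro-2H-pyran-3-yl (2E)-2-methylbut-2-enoate; 14 (3S,4S)-pent-1-ene-3,4-diyl diacetate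
Product: 15 (2S,3S)-2-[(1E,3S,4S)-3,4-bis(acetyloxy)pent-1-en-1-yl]-6-oxo-3,6-dihydro-2H-pyran-3-yl (2E)-2-methylbut-2-enoate
Conditions: 14 (3 equiv), second-generation Hoveyda–Grubbs catalyst RuCl2(=CH-C6H4-2-OiPr)(H2IMes) (10 mol%), CH2Cl2, 40 °C
Reagents that add atoms: none
Why: Olefin cross-metathesis between two slowly homodimerising allylic-ester olefins; the thermodynamically preferred E-alkene forms, the conjugated ring alkene and the tiglate do not react, and no stereocentre is touched.

**Compound list**
1 | dimethyl (4R,5R)-2,2-dimethyl-1,3-dioxolane-4,5-dicarboxylate | COC(=O)[C@@H]1OC(C)(C)O[C@H]1C(=O)OC | starting material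
2 | (4R,5R)-2,2-dimethyl-1,3-dioxolane-4,5-dicarboxylic acid | OC(=O)[C@@H]1OC(C)(C)O[C@H]1C(=O)O | intermediate
3 | (4R,5S)-5-ethenyl-2,2-dimethyl-1,3-dioxolane-4-carboxylic acid | OC(=O)[C@@H]1OC(C)(C)O[C@H]1C=C | intermediate
4 | (4S,5S)-4,5-diethenyl-2,2-dimethyl-1,3-dioxolane | C=C[C@@H]1OC(C)(C)O[C@H]1C=C | intermediate
5 | (3S,4S)-hexa-1,5-diene-3,4-diol | C=C[C@H](O)[C@@H](O)C=C | intermediate
6 | (3S,4S)-4-hydroxyhexa-1,5-dien-3-yl (2E)-2-methylbut-2-enoate | C/C=C(\C)C(=O)O[C@@H](C=C)[C@@H](O)C=C | intermediate
7 | (3S,4S)-4-(prop-2-enoyloxy)hexa-1,5-dien-3-yl (2E)-2-methylbut-2-enoate | C/C=C(\C)C(=O)O[C@@H](C=C)[C@@H](OC(=O)C=C)C=C | intermediate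
8 | (2S,3S)-2-ethenyl-6-oxo-3,6-dihydro-2H-pyran-3-yl (2E)-2-methylbut-2-enoate | C/C=C(\C)C(=O)O[C@H]1C=CC(=O)O[C@H]1C=C | intermediate
9 | (S)-but-3-yn-2-ol | C[C@H](O)C#C | starting material
10 | (S)-pent-3-yn-2-ol | C[C@H](O)C#CC | intermediate
11 | (2S,3Z)-pent-3-en-2-ol | C[C@H](O)/C=C\C | intermediate
12 | (2S,3S)-3-hydroperoxypent-4-en-2-ol | C[C@H](O)[C@@H](OO)C=C | intermediate
13 | (2S,3S)-pent-4-ene-2,3-diol | C[C@H](O)[C@@H](O)C=C | intermediate
14 | (3S,4S)-pent-1-ene-3,4-diyl diacetate | C=C[C@H](OC(C)=O)[C@H](C)OC(C)=O | intermediate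
15 | (2S,3S)-2-[(1E,3S,4S)-3,4-bis(acetyloxy)pent-1-en-1-yl]-6-oxo-3,6-dihydro-2H-pyran-3-yl (2E)-2-methylbut-2-enoate | C/C=C(\C)C(=O)O[C@H]1C=CC(=O)O[C@H]1/C=C/[C@H](OC(C)=O)[C@H](C)OC(C)=O | target

**Step count**
Total: 10 steps. Longest linear sequence: 7 steps (steps 1–6, then 10); the side-chain branch is steps 7–9.

**Steps most likely to fail**

Step 2 (the proposed new reaction). It has not been run on a 1,2-diacid. The radical next to a carboxylate could be over-oxidised and lose the second CO2 to give a dioxole. Any cis leakage in the first coupling reappears as the enantiomer after the second, so the optical purity of 4 must be checked. Compound 4 is also volatile. The fallback uses known chemistry and sets out from 1: reduction with i-Bu2AlH (2.1 equiv, toluene, −78 °C) gives (4R,5R)-2,2-dimethyl-1,3-dioxolane-4,5-dicarbaldehyde F1, which is not isolated but treated in the same flask with Ph3P=CH2 (from Ph3PCH3Br and KN(SiMe3)2, THF, −78 °C to rt). This one-pot reduction/Wittig methylenation comes back to the route at 4.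

Step 6. Both vinyl groups of 7 sit next to esters and initiate slowly, and the butenolide or oligomers may compete with the six-membered ring. The fallback sets out from 5 and changes the order of events. Monoacylation with acryloyl chloride (pyridine, −40 °C) gives (3S,4S)-4-hydroxyhexa-1,5-dien-3-yl prop-2-enoate F2. Its free allylic hydroxyl speeds metathesis at the vinyl group on its own carbon, so ring-closing metathesis with RuCl2(=CHPh)(H2IMes)(PCy3) is steered to (5S,6S)-6-ethenyl-5-hydroxy-5,6-dihydro-2H-pyran-2-one F3. Steglich esterification with tiglic acid (DCC, DMAP) then comes back to the route at 8.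

Step 10. Both partners carry allylic oxygen and are sluggish, so conversion may stall and homodimers of 14 may accumulate. The fallback sets out from 6 (with 14) and joins the fragments before the ring is closed. Hydroxyl-accelerated cross-metathesis at the vinyl group next to the free alcohol of 6 gives (3S,4S,5E,7S,8S)-7,8-bis(acetyloxy)-4-hydroxynona-1,5-dien-3-yl (2E)-2-methylbut-2-enoate F4. Acryloylation (acryloyl chloride, i-Pr2NEt) gives (3S,4S,5E,7S,8S)-7,8-bis(acetyloxy)-4-(prop-2-enoyloxy)nona-1,5-dien-3-yl (2E)-2-methylbut-2-enoate F5. F5 has only one terminal vinyl group, so ring-closing metathesis can give only the six-membered lactone and comes back to the route at 15.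

**Further compounds**
F1 | step 2 | (4R,5R)-2,2-dimethyl-1,3-dioxolane-4,5-dicarbaldehyde | O=C[C@@H]1OC(C)(C)O[C@H]1C=O
F2 | step 6 | (3S,4S)-4-hydroxyhexa-1,5-dien-3-yl prop-2-enoate | C=CC(=O)O[C@@H](C=C)[C@@H](O)C=C
F3 | step 6 | (5S,6S)-6-ethenyl-5-hydroxy-5,6-dihydro-2H-pyran-2-one | O[C@H]1C=CC(=O)O[C@H]1C=C
F4 | step 10 | (3S,4S,5E,7S,8S)-7,8-bis(acetyloxy)-4-hydroxynona-1,5-dien-3-yl (2E)-2-methylbut-2-enoate | C/C=C(\C)C(=O)O[C@@H](C=C)[C@@H](O)/C=C/[C@H](OC(C)=O)[C@H](C)OC(C)=O
F5 | step 10 | (3S,4S,5E,7S,8S)-7,8-bis(acetyloxy)-4-(prop-2-enoyloxy)nona-1,5-dien-3-yl (2E)-2-methylbut-2-enoate | C/C=C(\C)C(=O)O[C@@H](C=C)[C@@H](OC(=O)C=C)/C=C/[C@H](OC(C)=O)[C@H](C)OC(C)=O
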